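**Retrosynthetic overview**
1. Target 29 ⇐ late carbamoylation and MOM removal, and before that cross-metathesis and reduction on the two vinyl groups of the C2-symmetric [7.7]paracyclophane 19.
2. 19 ⇐ two molecules of monomer 15 by cutting both ring CH2–CH(aryl) bonds. Forward, this is a head-to-tail double SN2′ allyl–alkyl coupling whose second event closes the 22-membered ring. It is the only ring formed; both benzene rings come from 1.
3. Enabling feature: the two halves are identical, and each ring CH2 is bonded to a benzylic CH that sits on the resorcinol carbon between the two C–O carbons and carries the dichlorobutyl chain. The first two carbons of that chain can be a vinyl group, which makes this CH the γ-carbon of an allyl electrophile. The para placement of the two arms on a rigid benzene ring forbids cyclisation of the monomer.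
4. 15 ⇐ Evans syn-aldol (carbinol and methyl centres), allyl–copper chain extension, ortho-lithiation between the two OMOM groups, Still–Gennari olefination.

Key step: step 11

Assumption: one enantiomer of the DTBM-SEGPHOS–copper catalyst is taken to deliver the alkyl group to the face of the (Z)-allyl chloride that gives the (S)-configured benzylic centre; the facial preference for a γ-aryl substrate is not established, and the ligand enantiomer would be fixed in a first screen.

**Route**

Step 1
Reactants: 1 3,5-dihydroxybenzaldehyde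
Product: 2 3,5-bis(methoxymethoxy)benzaldehyde
Conditions: MOMCl, i-Pr2NEt, CH2Cl2, 0 °C to rt
Reagents that add atoms: chloromethyl methyl ether, COCCl
Why: O-alkylation of both phenols (Williamson-type) should give base-stable acetal ethers that later direct the ortho-lithiation.

Step 2
Reactants: 2 3,5-bis(methoxymethoxy)benzaldehyde; 3 (R)-4-benzyl-3-propanoyloxazolidin-2-one
Product: 5 (R)-4-benzyl-3-[(2R,3R)-3-[3,5-bis(methoxymethoxy)phenyl]-3-hydroxy-2-methylpropanoyl]oxazolidin-2-one, via boron enolate 4 (not isolated)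
Conditions: 3, n-Bu2BOTf, i-Pr2NEt, CH2Cl2, −78 to 0 °C; then 2, −78 to 0 °C; pH 7 buffer, MeOH, H2O2
Reagents that add atoms: none
Why: Evans syn-aldol reaction: the (Z)-boron enolate should react through a Zimmerman–Traxler chair on the face away from the benzyl group, which sets the carbinol and the methyl-bearing centres as the (2R,3R) syn pair under auxiliary control.

Step 3
Reactants: 5 aldol adduct
Product: 6 (R)-4-benzyl-3-[(2R,3R)-3-[3,5-bis(methoxymethoxy)phenyl]-3-[(tert-butyldimethylsilyl)oxy]-2-methylpropanoyl]oxazolidin-2-one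
Conditions: TBSOTf, 2,6-lutidine, CH2Cl2, 0 °C
Reagents that add atoms: tert-butyldimethylsilyl triflate, CC(C)(C)[Si](C)(C)OS(=O)(=O)C(F)(F)F
Why: Silylation of the secondary benzylic alcohol with the reactive triflate should block retro-aldol cleavage and protect the oxygen until the carbamate is installed.

Step 4
Reactants: 6 silylated imide
Product: 7 (2S,3R)-3-[3,5-bis(methoxymethoxy)phenyl]-3-[(tert-butyldimethylsilyl)oxy]-2-methylpropan-1-ol
Conditions: LiBH4, MeOH (1 equiv), THF, 0 °C
Reagents that add atoms: none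
Why: Reductive cleavage of the N-acyl oxazolidinone by borohydride should give the primary alcohol and release the auxiliary without touching either stereocentre.

Step 5
Reactants: 7 primary alcohol
Product: 8 {[(1R,2R)-1-[3,5-bis(methoxymethoxy)phenyl]-3-iodo-2-methylpropyl]oxy}(tert-butyl)dimethylsilane
Conditions: I2, PPh3, imidazole, CH2Cl2, 0 °C to rt
Reagents that add atoms: iodine, II
Why: Appel-type iodination (Garegg–Samuelsson conditions) should convert the primary alcohol into the iodide under neutral conditions that MOM and TBS ethers tolerate.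

Step 6
Reactants: 8 primary iodide
Product: 9 {[(1R,2S)-1-[3,5-bis(methoxymethoxy)phenyl]-2-methylhex-5-en-1-yl]oxy}(tert-butyl)dimethylsilane
Conditions: allylMgBr, CuI (10 mol %), THF, −30 to 0 °C
Reagents that add atoms: allylmagnesium bromide, C=CC[Mg]Br
Why: Copper-catalysed Grignard–alkyl halide coupling (Kochi type) should displace the primary iodide and complete the hexenyl chain whose terminal carbon becomes the ring CH2 of the key bond.

Step 7
Reactants: 9 hexenyl arene
Product: 11 4-[(1R,2S)-1-[(tert-butyldimethylsilyl)oxy]-2-methylhex-5-en-1-yl]-2,6-bis(methoxymethoxy)benzaldehyde, via aryllithium 10 (not isolated)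
Conditions: n-BuLi, THF, 0 °C; DMF, 0 °C to rt; H2O
Reagents that add atoms: N,N-dimethylformamide, CN(C)C=O
Why: Directed ortho-metalation should occur at the ring carbon between the two cooperating OMOM groups, and formylation of the aryllithium puts the future benzylic carbon para to the carbinol arm.

Step 8
Reactants: 11 aldehyde
Product: 12 methyl (Z)-3-{4-[(1R,2S)-1-[(tert-butyldimethylsilyl)oxy]-2-methylhex-5-en-1-yl]-2,6-bis(methoxymethoxy)phenyl}prop-2-enoate
Conditions: (CF3CH2O)2P(O)CH2CO2Me, KHMDS, 18-crown-6, THF, −78 °C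
Reagents that add atoms: methyl bis(2,2,2-trifluoroethyl)phosphonoacetate, COC(=O)CP(=O)(OCC(F)(F)F)OCC(F)(F)F
Why: Still–Gennari olefination of the non-enolisable aryl aldehyde should give the (Z)-enoate by kinetically controlled, fast elimination from the trifluoroethyl phosphonate adduct.

Step 9
Reactants: 12 (Z)-enoate
Product: 13 (Z)-3-{4-[(1R,2S)-1-[(tert-butyldimethylsilyl)oxy]-2-methylhex-5-en-1-yl]-2,6-bis(methoxymethoxy)phenyl}prop-2-en-1-ol
Conditions: DIBAL-H, CH2Cl2, −78 °C; Rochelle salt
Reagents that add atoms: none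
Why: 1,2-Reduction of the enoate by DIBAL-H should give the allylic alcohol with the Z geometry intact.

Step 10
Reactants: 13 (Z)-allylic alcohol
Product: 15 {[(1R,2S)-1-{4-[(Z)-3-chloroprop-1-en-1-yl]-3,5-bis(methoxymethoxy)phenyl}-2-methylhex-5-en-1-yl]oxy}(tert-butyl)dimethylsilane, via allyl mesylate 14 (not isolated)
Conditions: MsCl, 2,4,6-collidine, LiCl, DMF, 0 °C; used at once
Reagents that add atoms: lithium chloride, [Li+].[Cl-]
Why: Collington–Meyers chlorination (mesylate formed in the flask, SN2 by chloride at the primary carbon) should give the allyl chloride without allylic transposition or Z to E isomerisation.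

Step 11
Reactants: 15 (Z)-allyl chloride monomer (two molecules)
Product: 19 C2-symmetric divinyl [7.7]paracyclophane (bridges aryl–CH(OTBS)–CH(CH3)–(CH2)4–CH(CH=CH2)–aryl′; carbinol carbons R; methyl-bearing carbons S; vinyl-bearing benzylic carbons S), via alkylborane 16 (not isolated), via ethoxyborate 17 (not isolated), via linear dimer 18 (not isolated)
Conditions: 9-BBN-H dimer (0.5 equiv), THF, 0 to 60 °C; EtOK (1.0 equiv), 0 °C; syringe-pump addition to CuOTf·(toluene)0.5 (20 mol %), DTBM-SEGPHOS (22 mol %, using the enantiomer that gives 19), 1,4-dioxane, 25 °C, final 2 mM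
Reagents that add atoms: none
Why: Proposed new method: hydroboration gives a primary alkyl-9-BBN that, as its ethoxyborate, transmetallates to a chiral bisphosphine–alkylcopper(I), which attacks the γ-carbon of the (Z)-allyl chloride anti to chloride (SN2′; formal oxidative addition to a γ-σ-allylcopper(III), then fast reductive elimination), so that one intermolecular head-to-tail coupling is followed by the same event inside the linear dimer. The closest known reaction is the copper-catalysed, γ-selective, enantioselective allyl–alkyl coupling of alkyl-9-BBN reagents with (Z)-allyl chlorides, which is known between two separate partners but not as a cyclodimerisation or with a γ-(2,6-dialkoxyaryl) group. The 22-membered ring is closed by an exo-mode SN2′ macrocyclisation: the attacked benzylic carbon enters the ring and the shifted double bond stays outside as the vinyl group. Both new benzylic stereocentres are set by the ligand (catalyst control; the remote carbinol and methyl centres should have no say), and products of wrong-face attack are diastereomers that should be separable. The step needs γ- over α-attack, head-to-tail cyclodimerisation over oligomerisation, and chemoselective hydroboration. The Z geometry and the twisted, non-conjugated di-ortho-substituted aryl ring disfavour the π-allyl equilibration that leads to α-products; the para relationship of the two arms on a rigid benzene ring rules out cyclisation of the monomer (a [7]paracyclophane); high dilution favours ring closure of the dimer; and 9-BBN should take the monosubstituted alkene in preference to the hindered 1,2-disubstituted one.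

Step 12
Reactants: 20 dichloromethane; 21 allyl bromide
Product: 23 4,4-dichlorobut-1-ene, via dichloromethyllithium 22 (not isolated)
Conditions: n-BuLi, THF, −100 °C; allyl bromide, HMPA, −100 to −78 °C; distillation
Reagents that add atoms: none
Why: Alkylation of the Köbrich carbenoid dichloromethyllithium by the reactive allylic bromide (SN2) should give the gem-dichloride partner for cross-metathesis in one operation.

Step 13
Reactants: 19 divinyl macrocycle; 23 4,4-dichlorobut-1-ene (excess)
Product: 24 macrocycle as 19 with each vinyl group replaced by (E)-4,4-dichlorobut-1-en-1-yl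
Conditions: Hoveyda–Grubbs II (10 mol %), 23 (10 equiv), CH2Cl2, 40 °C
Reagents that add atoms: none
Why: Olefin cross-metathesis between the allylically branched vinyl groups and an excess of the unhindered terminal alkene should give the chain-extended alkenes (mainly E; the geometry is removed in step 14) with loss of ethene.

Step 14
Reactants: 24 bis(dichlorobutenyl) macrocycle
Product: 25 macrocycle as 19 with each vinyl group replaced by 4,4-dichlorobutyl (benzylic carbons S)
Conditions: TsNHNH2, NaOAc, DME/H2O, 85 °C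
Reagents that add atoms: none
Why: Diimide reduction should saturate the two disubstituted alkenes by concerted syn hydrogen transfer without hydrogenolysis of C–Cl or benzylic C–O bonds.

Step 15
Reactants: 25 saturated bis-TBS ether
Product: 26 macrocyclic diol (two free benzylic secondary alcohols, four MOM ethers, two 4,4-dichlorobutyl chains)
Conditions: HF·pyridine, pyridine, THF, 0 °C to rt
Reagents that add atoms: none
Why: Fluoride-mediated desilylation under buffered, weakly acidic conditions should free both carbinols while leaving the aryl MOM ethers and avoiding base-induced loss of HCl from the CHCl2 groups.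

Step 16
Reactants: 26 diol
Product: 28 macrocyclic bis(carbamate) tetrakis(MOM) ether, via N-trichloroacetyl carbamate 27 (not isolated)
Conditions: Cl3CC(O)NCO, CH2Cl2, 0 °C; then K2CO3 (cat.), MeOH, rt
Reagents that add atoms: trichloroacetyl isocyanate, O=C=NC(=O)C(Cl)(Cl)Cl
Why: Addition of the hindered secondary alcohols to the highly electrophilic acyl isocyanate, followed by methanolysis of the N-trichloroacetyl group (Kočovský carbamoylation), should give the primary carbamates with retention at the carbinol carbons.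

Step 17
Reactants: 28 bis(carbamate) tetrakis(MOM) ether
Product: 29 target CNP0205627.1
Conditions: HCl (3 M in MeOH), THF, 40 °C
Reagents that add atoms: none
Why: Acid-catalysed transacetalisation to dimethoxymethane should free the four phenols; the carbinol carbons are meta to both ring oxygens, so the benzylic carbamates are not activated for ionisation, and the gem-dichlorides are inert.

**Compound list**

1 | 3,5-dihydroxybenzaldehyde | O=Cc1cc(O)cc(O)c1 | starting material
2 | 3,5-bis(methoxymethoxy)benzaldehyde | COCOc1cc(C=O)cc(OCOC)c1 | intermediate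
3 | (R)-4-benzyl-3-propanoyloxazolidin-2-one | CCC(=O)N1[C@H](Cc2ccccc2)COC1=O | starting material
4 | (Z)-dibutylboron enolate of 3 | C/C=C(\OB(CCCC)CCCC)N1[C@H](Cc2ccccc2)COC1=O | intermediate
5 | (R)-4-benzyl-3-[(2R,3R)-3-[3,5-bis(methoxymethoxy)phenyl]-3-hydroxy-2-methylpropanoyl]oxazolidin-2-one | COCOc1cc(cc(OCOC)c1)[C@H](O)[C@@H](C)C(=O)N1[C@H](Cc2ccccc2)COC1=O | intermediate
6 | (R)-4-benzyl-3-[(2R,3R)-3-[3,5-bis(methoxymethoxy)phenyl]-3-[(tert-butyldimethylsilyl)oxy]-2-methylpropanoyl]oxazolidin-2-one | COCOc1cc(cc(OCOC)c1)[C@H](O[Si](C)(C)C(C)(C)C)[C@@H](C)C(=O)N1[C@H](Cc2ccccc2)COC1=O | intermediate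
7 | (2S,3R)-3-[3,5-bis(methoxymethoxy)phenyl]-3-[(tert-butyldimethylsilyl)oxy]-2-methylpropan-1-ol | COCOc1cc(cc(OCOC)c1)[C@H](O[Si](C)(C)C(C)(C)C)[C@@H](C)CO | intermediate
8 | {[(1R,2R)-1-[3,5-bis(methoxymethoxy)phenyl]-3-iodo-2-methylpropyl]oxy}(tert-butyl)dimethylsilane | COCOc1cc(cc(OCOC)c1)[C@H](O[Si](C)(C)C(C)(C)C)[C@@H](C)CI | intermediate
9 | {[(1R,2S)-1-[3,5-bis(methoxymethoxy)phenyl]-2-methylhex-5-en-1-yl]oxy}(tert-butyl)dimethylsilane | COCOc1cc(cc(OCOC)c1)[C@H](O[Si](C)(C)C(C)(C)C)[C@@H](C)CCC=C | intermediate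
10 | aryllithium from 9, lithium on the ring carbon between the two OMOM groups | COCOc1cc(cc(OCOC)c1[Li])[C@H](O[Si](C)(C)C(C)(C)C)[C@@H](C)CCC=C | intermediate
11 | 4-[(1R,2S)-1-[(tert-butyldimethylsilyl)oxy]-2-methylhex-5-en-1-yl]-2,6-bis(methoxymethoxy)benzaldehyde | COCOc1cc(cc(OCOC)c1C=O)[C@H](O[Si](C)(C)C(C)(C)C)[C@@H](C)CCC=C | intermediate
12 | methyl (Z)-3-{4-[(1R,2S)-1-[(tert-butyldimethylsilyl)oxy]-2-methylhex-5-en-1-yl]-2,6-bis(methoxymethoxy)phenyl}prop-2-enoate | COC(=O)/C=C\c1c(OCOC)cc(cc1OCOC)[C@H](O[Si](C)(C)C(C)(C)C)[C@@H](C)CCC=C | intermediate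
13 | (Z)-3-{4-[(1R,2S)-1-[(tert-butyldimethylsilyl)oxy]-2-methylhex-5-en-1-yl]-2,6-bis(methoxymethoxy)phenyl}prop-2-en-1-ol | OC/C=C\c1c(OCOC)cc(cc1OCOC)[C@H](O[Si](C)(C)C(C)(C)C)[C@@H](C)CCC=C | intermediate
14 | methanesulfonate of 13 | CS(=O)(=O)OC/C=C\c1c(OCOC)cc(cc1OCOC)[C@H](O[Si](C)(C)C(C)(C)C)[C@@H](C)CCC=C | intermediate
15 | {[(1R,2S)-1-{4-[(Z)-3-chloroprop-1-en-1-yl]-3,5-bis(methoxymethoxy)phenyl}-2-methylhex-5-en-1-yl]oxy}(tert-butyl)dimethylsilane | ClC/C=C\c1c(OCOC)cc(cc1OCOC)[C@H](O[Si](C)(C)C(C)(C)C)[C@@H](C)CCC=C | intermediate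
16 | B-alkyl-9-BBN from 15 (boron on the terminal carbon of the now saturated hexyl chain; allyl chloride intact) | ClC/C=C\c1c(OCOC)cc(cc1OCOC)[C@H](O[Si](C)(C)C(C)(C)C)[C@@H](C)CCCCB1C2CCCC1CCC2 | intermediate
17 | potassium B-ethoxyborate of 16 | ClC/C=C\c1c(OCOC)cc(cc1OCOC)[C@H](O[Si](C)(C)C(C)(C)C)[C@@H](C)CCCC[B-]1(OCC)C2CCCC1CCC2.[K+] | intermediate
18 | linear head-to-tail dimer: one new CH2–CH(aryl)(vinyl) bond (S), one (Z)-allyl chloride end, one ethoxyborate end | ClC/C=C\c1c(OCOC)cc(cc1OCOC)[C@H](O[Si](C)(C)C(C)(C)C)[C@@H](C)CCCC[C@@H](C=C)c1c(OCOC)cc(cc1OCOC)[C@H](O[Si](C)(C)C(C)(C)C)[C@@H](C)CCCC[B-]1(OCC)C2CCCC1CCC2.[K+] | intermediate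
19 | C2-symmetric divinyl [7.7]paracyclophane: two 2,6-bis(methoxymethoxy)-1,4-phenylene rings joined by two bridges –CH(OTBS)–CH(CH3)–(CH2)4–CH(CH=CH2)–, the vinyl-bearing carbon on the ring carbon between the OMOM groups; carbinol carbons R, methyl-bearing carbons S, vinyl-bearing carbons S | C[C@H]1CCCC[C@@H](C=C)c2c(OCOC)cc(cc2OCOC)[C@H](O[Si](C)(C)C(C)(C)C)[C@@H](C)CCCC[C@@H](C=C)c2c(OCOC)cc(cc2OCOC)[C@@H]1O[Si](C)(C)C(C)(C)C | intermediate
20 | dichloromethane | ClCCl | starting material
21 | allyl bromide | C=CCBr | starting material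
22 | dichloromethyllithium | [Li]C(Cl)Cl | intermediate
23 | 4,4-dichlorobut-1-ene | C=CCC(Cl)Cl | intermediate
24 | macrocycle as 19 with (E)-4,4-dichlorobut-1-en-1-yl in place of each vinyl group (benzylic carbons S) | C[C@H]1CCCC[C@@H](/C=C/CC(Cl)Cl)c2c(OCOC)cc(cc2OCOC)[C@H](O[Si](C)(C)C(C)(C)C)[C@@H](C)CCCC[C@@H](/C=C/CC(Cl)Cl)c2c(OCOC)cc(cc2OCOC)[C@@H]1O[Si](C)(C)C(C)(C)C | intermediate
25 | macrocycle as 19 with 4,4-dichlorobutyl in place of each vinyl group (benzylic carbons S) | C[C@H]1CCCC[C@@H](CCCC(Cl)Cl)c2c(OCOC)cc(cc2OCOC)[C@H](O[Si](C)(C)C(C)(C)C)[C@@H](C)CCCC[C@@H](CCCC(Cl)Cl)c2c(OCOC)cc(cc2OCOC)[C@@H]1O[Si](C)(C)C(C)(C)C | intermediate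
26 | macrocyclic diol: 25 without the two TBS groups (carbinol carbons R) | C[C@H]1CCCC[C@@H](CCCC(Cl)Cl)c2c(OCOC)cc(cc2OCOC)[C@H](O)[C@@H](C)CCCC[C@@H](CCCC(Cl)Cl)c2c(OCOC)cc(cc2OCOC)[C@@H]1O | intermediate
27 | bis(N-trichloroacetylcarbamate) of 26 | C[C@H]1CCCC[C@@H](CCCC(Cl)Cl)c2c(OCOC)cc(cc2OCOC)[C@H](OC(=O)NC(=O)C(Cl)(Cl)Cl)[C@@H](C)CCCC[C@@H](CCCC(Cl)Cl)c2c(OCOC)cc(cc2OCOC)[C@@H]1OC(=O)NC(=O)C(Cl)(Cl)Cl | intermediate
28 | bis(carbamate) of 26 (OC(O)NH2 on both carbinol carbons; four MOM ethers) | C[C@H]1CCCC[C@@H](CCCC(Cl)Cl)c2c(OCOC)cc(cc2OCOC)[C@H](OC(N)=O)[C@@H](C)CCCC[C@@H](CCCC(Cl)Cl)c2c(OCOC)cc(cc2OCOC)[C@@H]1OC(N)=O | intermediate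
29 | CNP0205627.1: [7.7]paracyclophane with two resorcinol rings, two carbamoyloxy carbons (R), two methyl-bearing carbons (S) and two 4,4-dichlorobutyl-bearing benzylic carbons (S) | C[C@H]1CCCC[C@@H](CCCC(Cl)Cl)c2c(O)cc(cc2O)[C@H](OC(N)=O)[C@@H](C)CCCC[C@@H](CCCC(Cl)Cl)c2c(O)cc(cc2O)[C@@H]1OC(N)=O | target

**Step count and risks**

Total steps: 17. Longest linear sequence: 16 (steps 1–11 and 13–17); step 12 is a one-step side branch.

Steps most likely to fail:

1. Step 11 (proposed new method). The risks are oligomerisation in place of ring closure, attack at the unhindered α-carbon in place of the aryl-flanked γ-carbon, and loss of the labile (Z)-allyl chloride (ionisation, Z to E isomerisation, participation of the neighbouring OMOM oxygen). The fallback sets out from 15 and returns at 25; it makes the same benzylic centre by the established two-component form of the coupling, with the side chain as the nucleophile, and closes the ring at the neighbouring bond by metathesis. Alkene 23 is hydroborated with 9-BBN to 9-(4,4-dichlorobutyl)-9-borabicyclo[3.3.1]nonane F1, which EtOK converts into its potassium ethoxyborate F2. Copper-catalysed coupling of F2 with 15 under CuOTf/DTBM-SEGPHOS (of the handedness that delivers the 3R centre, opposite to that used in step 11 because the alkyl and vinyl groups exchange roles) should give the diene tert-butyl{[(1R,2S)-1-{4-[(3R)-7,7-dichlorohept-1-en-3-yl]-3,5-bis(methoxymethoxy)phenyl}-2-methylhex-5-en-1-yl]oxy}dimethylsilane F3. Head-to-tail ring-closing metathesis dimerisation of F3 (Grubbs II, CH2Cl2, 40 °C, reversible conditions that favour the unstrained [7.7]paracyclophane) should give the macrocyclic (E,E)-diene F4. Diimide reduction of F4 under the conditions of step 14 gives 25.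

2. Step 13. The risk is slow or incomplete cross-metathesis at the two vinyl groups, which sit next to a congested benzylic carbon, with homodimerisation of 23 consuming the catalyst. The fallback sets out from 19 and returns at 25; it builds the chain by radical addition. Hydroboration of both vinyl groups with 9-BBN gives the bis(9-BBN) adduct F5; NaOH/H2O2 oxidation gives the bis(2-hydroxyethyl) macrocyclic diol F6; I2/PPh3/imidazole gives the bis(2-iodoethyl) macrocycle F7. Giese addition of the derived primary radicals to 1,1-dichloroethene ((Me3Si)3SiH, Et3B/air, rt), with hydrogen transfer to the α,α-dichloroalkyl radical, should give 25 directly.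

3. Step 17. The risk is slow cleavage of four hindered MOM ethers, with solvolysis of the benzylic carbamates or capture of methoxymethyl cations by the freed resorcinol rings during long acid exposure. The fallback sets out from 26 and returns at 29; it removes the MOM groups before any carbamate is present. Treatment of 26 with methanolic HCl gives the macrocyclic hexaol F8. Exhaustive reaction with trichloroacetyl isocyanate gives the hexakis(N-trichloroacetylcarbamate) F9. K2CO3 in MeOH should then remove all trichloroacetyl groups and cleave the four base-labile aryl carbamates (E1cB loss of the phenoxide), leaving the two alkyl carbamates of 29.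

Further compounds
F1 | step 11 | 9-(4,4-dichlorobutyl)-9-borabicyclo[3.3.1]nonane | ClC(Cl)CCCB1C2CCCC1CCC2
F2 | step 11 | potassium B-ethoxyborate of F1 | CCO[B-]1(CCCC(Cl)Cl)C2CCCC1CCC2.[K+]
F3 | step 11 | tert-butyl{[(1R,2S)-1-{4-[(3R)-7,7-dichlorohept-1-en-3-yl]-3,5-bis(methoxymethoxy)phenyl}-2-methylhex-5-en-1-yl]oxy}dimethylsilane | C=C[C@@H](CCCC(Cl)Cl)c1c(OCOC)cc(cc1OCOC)[C@H](O[Si](C)(C)C(C)(C)C)[C@@H](C)CCC=C
F4 | step 11 | macrocyclic (E,E)-diene: as 25 with a double bond between the two ring carbons next to each dichlorobutyl-bearing carbon (that carbon formally R) | C[C@H]1CC/C=C/[C@@H](CCCC(Cl)Cl)c2c(OCOC)cc(cc2OCOC)[C@H](O[Si](C)(C)C(C)(C)C)[C@@H](C)CC/C=C/[C@@H](CCCC(Cl)Cl)c2c(OCOC)cc(cc2OCOC)[C@@H]1O[Si](C)(C)C(C)(C)C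
F5 | step 13 | bis(9-BBN) adduct of 19 (each vinyl group converted into CH2CH2–9-BBN) | C[C@H]1CCCC[C@@H](CCB3C4CCCC3CCC4)c2c(OCOC)cc(cc2OCOC)[C@H](O[Si](C)(C)C(C)(C)C)[C@@H](C)CCCC[C@@H](CCB3C4CCCC3CCC4)c2c(OCOC)cc(cc2OCOC)[C@@H]1O[Si](C)(C)C(C)(C)C
F6 | step 13 | bis(2-hydroxyethyl) macrocycle (as 19 with CH2CH2OH in place of each vinyl group) | C[C@H]1CCCC[C@@H](CCO)c2c(OCOC)cc(cc2OCOC)[C@H](O[Si](C)(C)C(C)(C)C)[C@@H](C)CCCC[C@@H](CCO)c2c(OCOC)cc(cc2OCOC)[C@@H]1O[Si](C)(C)C(C)(C)C
F7 | step 13 | bis(2-iodoethyl) macrocycle (as 19 with CH2CH2I in place of each vinyl group) | C[C@H]1CCCC[C@@H](CCI)c2c(OCOC)cc(cc2OCOC)[C@H](O[Si](C)(C)C(C)(C)C)[C@@H](C)CCCC[C@@H](CCI)c2c(OCOC)cc(cc2OCOC)[C@@H]1O[Si](C)(C)C(C)(C)C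
F8 | step 17 | macrocyclic hexaol (26 without the four MOM groups) | C[C@H]1CCCC[C@@H](CCCC(Cl)Cl)c2c(O)cc(cc2O)[C@H](O)[C@@H](C)CCCC[C@@H](CCCC(Cl)Cl)c2c(O)cc(cc2O)[C@@H]1O
F9 | step 17 | hexakis(N-trichloroacetylcarbamate) of F8 | C[C@H]1CCCC[C@@H](CCCC(Cl)Cl)c2c(OC(=O)NC(=O)C(Cl)(Cl)Cl)cc(cc2OC(=O)NC(=O)C(Cl)(Cl)Cl)[C@H](OC(=O)NC(=O)C(Cl)(Cl)Cl)[C@@H](C)CCCC[C@@H](CCCC(Cl)Cl)c2c(OC(=O)NC(=O)C(Cl)(Cl)Cl)cc(cc2OC(=O)NC(=O)C(Cl)(Cl)Cl)[C@@H]1OC(=O)NC(=O)C(Cl)(Cl)Cl
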